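Remark on the chemistry: positions are numbered as in eudesmane (ring A = C1–C5 and C10, ring B = C5–C10); α is the face opposite the C10 methyl group. Compounds 15–26 lack C11–C13 and are named as 11,12,13-trinoreudesmanes; the SMILES strings define every structure. The open-chain hydroperoxide is taken as the form to be made.

## Analysis of the target

The target 31 is a eudesmane, a trans-fused decalin. Ring A is saturated, and ring B holds a C6=C7–C8=O enone whose α-carbon C7 carries a 2-hydroperoxyprop-2-yl group (C11–C13). There are four stereocentres, C3 (R), C4 (S), C5 (R) and C10 (R), of which C3–C4–C5 are contiguous and C4 and C10 are fully substituted. The C10 methyl is β and axial and H5 is α. The C3 angelate (axial) and the C4 acetate (equatorial) are cis on the α-face, and the C4 methyl is β, syn-diaxial to the C10 methyl. Sensitive groups are the tertiary allylic hydroperoxide (reduction, acid- or base-induced cleavage, addition to the C8 ketone), the Z-configured angelate (isomerisation to the tiglate), the tertiary acetate and the γ-hydrogen at C5. The synthesis is hard for three reasons: the quaternary C10 must be set in the absolute sense without a neighbouring heteroatom, the hindered secondary/tertiary diol must carry two different acyl groups, and the peroxide has to come last. The strategy rests on the pair C3-oxygen/C4-methyl. It is the enol-ether form of a cyclohexene C3=C4, the adduct of a 2-silyloxydiene C2=C3–C4=C5 and an alkene C10=C1 that bears the C10 methyl. Diene and alkene are linked through C6–C9 of ring B, so one intramolecular cycloaddition makes both rings. The C8 ketone can first serve as a carbinol stereocentre in that tether, and the C7 side chain is acetone plus oxygen.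

## Retrosynthetic reasoning

**O–C11 bond.** Cutting the O–C11 bond of 31 and moving the alkene from C6=C7 back to C7=C11 gives the isopropylidene enone 30. The cut is placed here because the peroxide tolerates almost no later chemistry. The forward ene photo-oxygenation must bond oxygen to C11 and take hydrogen from C6, which is the regiochemistry a carbonyl group imposes on its s-cis enone.

**C7=C11 bond.** Cutting this bond of 30 gives the ring B ketone 25 and acetone 27, joined through the enol silane 26 and the aldol 28. This removes three carbons in one aldol condensation. The forward reaction has to enolise C8 towards C7 and not towards the neopentyl C9, without base that would harm the esters.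

**Ester C–O bonds and the C8 oxidation level.** Ketone 25 is traced through alcohol 24 and silyl ether 23 to the hydroxy angelate 22, and then to the cis-diol 19 and angelic acid 20. The secondary C3 hydroxyl is acylated before the tertiary C4 hydroxyl, so no selectivity problem and no acyl migration arise. C8 stays a protected carbinol until its stereochemical task is done.

**C3–H and C4–O bonds.** Diol 19 comes from the α-hydroxy ketone 18 by hydride addition to C3. Ketone 18 comes from the enol ether 15 by oxidation at C4. The enol ether is the reason for choosing a silyloxydiene: it fixes the regiochemistry of the oxidation and lets the reagent approach anti to the C10 methyl.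

**C1–C2 and C5–C10 bonds (the key disconnection).** Cutting both bonds of 15 opens rings A and B together and gives the acyclic triene 14. No other pair of bonds removes both rings, both ring-fusion stereocentres and the C3=C4 enol ether in one operation. The forward cycloaddition must select one alkene face (through C8) and the trans ring fusion.

**C2=C3 enol ether and C4=C5 bond.** Triene 14 is the kinetic enol silyl ether of enone 12. Cutting the C4=C5 bond of 12 gives aldehyde 10 and the stabilised ylide 11, which delivers the E geometry the diene needs.

**C6–C7 and C9–C10 bonds.** Aldehyde 10 is traced through nitrile 8 to hydroxy nitrile 7, made from epoxide 4 and acetonitrile 5 (C6–C7 bond). Epoxide 4 comes through chlorohydrin 3 from (S)-epichlorohydrin 1 and the Grignard reagent 2 (C9–C10 bond). Both openings occur at a CH2 terminus, so the single purchased stereocentre becomes C8 unchanged.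

## Alternatives that were turned down

**Alternative 1:** Ring A is taken from a prochiral 4,4-disubstituted cyclohexadienone A1 and the bonds C5–C6 and C4–C15 are disconnected. In the forward step a chiral copper–bisphosphine catalyst adds a vinyl nucleophile to one of the two enantiotopic enone arms of A1, and the enolate is methylated, giving the cyclohexenone A2.
- For it: the absolute configuration of the quaternary C10 comes from a catalyst in one step from an achiral substrate. Addition anti to the larger C10 substituent should give the correct C5/C10 relationship. On this point it is better founded than the chosen cycloaddition, whose ring-fusion selectivity is open.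
- Against it for this target: the C4 centre made by the methylation is a C–H centre, but the target needs a fully substituted C4 carbinol, so this stereocentre has to be made again by enolate oxidation. The second enone of ring A must be reduced away. Ring B has to be built afterwards in separate steps (oxidative cleavage of the vinyl group, ketal removal, aldol closure), and the side chain must still be attached.
- Comparison: the chosen route gives both rings and the C3/C4 oxidation pattern in one step, and its sequence after the key step is shorter. It pays for this with less certain stereocontrol.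

**Alternative 2:** The C9–C10 bond is disconnected. In the forward step a phenol A3 with a tethered allylic carbonate is dearomatised by a chiral palladium–phosphine catalyst: the para carbon of the phenolate attacks the 2-substituted π-allyl unit and closes ring B, giving the cross-conjugated dienone A4.
- For it: C10 is created catalytically. The exocyclic methylene at C8 is a ketone surrogate that needs no protecting group and no stereocentre, which is simpler than the C8 carbinol of the chosen route.
- Against it for this target: A4 has no C5 stereocentre and no oxygen at C4. Two enone double bonds and the methylene group would have to be told apart, C4=C5 reduced to the trans fusion and C4 hydroxylated. The tether can also reach the methyl-bearing ortho carbon through an equally six-membered closure, so ortho/para and O- versus C-alkylation are open. The tetrasubstituted arene A3 itself needs several steps.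
- Comparison: in the chosen route the tether leaves no regiochemical choice and C5 is set in the ring-forming step. A4 would need a longer redox sequence than 15.

**Alternative 3:** Ring B is disconnected at C5–C6 and C9–C10 as an intermolecular Diels–Alder adduct. In the forward step diene A5 adds to the keto ester A6, activated at the ketone by a chiral oxazaborolidinium Lewis acid, to give the cyclohexene A7.
- For it: the trans relationship of C5 and C10 follows stereospecifically from the E geometry of A6, and the absolute configuration comes from the catalyst. On both points it is stronger than the chosen step. The enol ether also sits at C8, where the ketone is needed.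
- Against it for this target: a trisubstituted dienophile that forms a quaternary centre reacts sluggishly with a 2-silyloxybutadiene, and the regiochemistry depends on the ketone and not the ester directing. Ring A must then be annulated between the ester carbon (C1) and the acetyl carbon (C4) by inserting C2 and C3. C1 has to be deoxygenated to a methylene group, and the C3/C4 diol stereochemistry must be built separately.
- Comparison: the chosen strategy delivers the complete bicyclic skeleton with the C3=C4 enol ether in one step. It is shorter and has less redox traffic, at the price of a less predictable ring fusion.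

Key step: step 8

## Route

Step 1
Reactants: 1 (S)-epichlorohydrin; 2 isopropenylmagnesium bromide
Product: 3 (S)-1-chloro-4-methylpent-4-en-2-ol
Conditions: CuI (10 mol%), THF, −40 → −20 °C; aq. NH4Cl
Reagents that add atoms: isopropenylmagnesium bromide (2), CC(=C)[Mg]Br
Why: Copper-catalysed Grignard opening of a terminal epoxide (SN2 at the unsubstituted carbon); the stereocentre is not touched, so the configuration of 1 is carried into 3, and the primary chloride survives at low temperature.

Step 2
Reactants: 3 (S)-1-chloro-4-methylpent-4-en-2-ol
Product: 4 (S)-2-(2-methylprop-2-en-1-yl)oxirane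
Conditions: KOH (powdered), Et2O, 0 °C → rt
Reagents that add atoms: none
Why: Intramolecular Williamson etherification of the chlorohydrin; the C–O bond at the stereocentre is not broken, so the configuration is retained (the volatile epoxide should be used as a concentrated solution).

Step 3
Reactants: 4 (S)-2-(2-methylprop-2-en-1-yl)oxirane; 5 acetonitrile
Product: 7 (R)-4-hydroxy-6-methylhept-6-enenitrile, via lithioacetonitrile 6 (not isolated)
Conditions: MeCN, n-BuLi, THF, −78 °C; then 4, −78 → 0 °C; aq. NH4Cl
Reagents that add atoms: acetonitrile (5), CC#N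
Why: LiCH2CN is a small carbanion that opens monosubstituted epoxides at the CH2 terminus (SN2); this adds C6 and C5 with the aldehyde carbon masked as a nitrile and leaves the carbinol centre (future C8) untouched, the descriptor changing to R only by priority.

Step 4
Reactants: 7 (R)-4-hydroxy-6-methylhept-6-enenitrile
Product: 8 (R)-4-(tert-butyldimethylsilyloxy)-6-methylhept-6-enenitrile
Conditions: TBSCl, imidazole, DMF, rt
Reagents that add atoms: tert-butyldimethylsilyl chloride, CC(C)(C)[Si](C)(C)Cl
Why: Standard silylation of a secondary alcohol; the ether is the bulky equatorial group of the later tether and prevents oxa-Michael addition to the enone of step 6.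

Step 5
Reactants: 8 (R)-4-(tert-butyldimethylsilyloxy)-6-methylhept-6-enenitrile
Product: 10 (R)-4-(tert-butyldimethylsilyloxy)-6-methylhept-6-enal, via N-(diisobutylalumanyl)imine 9 (not isolated)
Conditions: i-Bu2AlH, CH2Cl2, −78 °C; aq. KNaC4H4O6 (tartrate), rt
Reagents that add atoms: water, O
Why: Partial reduction of a nitrile to the N-aluminated imine, which is hydrolysed on work-up to the aldehyde; no acid-labile protecting group has to be removed, and the silyl ether and the 1,1-disubstituted alkene are inert at −78 °C.

Step 6
Reactants: 10 (R)-4-(tert-butyldimethylsilyloxy)-6-methylhept-6-enal; 11 3-(triphenyl-λ5-phosphanylidene)butan-2-one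
Product: 12 (3E,7R)-7-(tert-butyldimethylsilyloxy)-3,9-dimethyldeca-3,9-dien-2-one
Conditions: PhMe, 100 °C
Reagents that add atoms: 3-(triphenyl-λ5-phosphanylidene)butan-2-one (11), CC(=O)C(C)=P(c1ccccc1)(c1ccccc1)c1ccccc1
Why: Wittig olefination with a stabilised α-methyl keto ylide gives the E trisubstituted enone under thermodynamic control of the oxaphosphetane; this places the tether on the outside of the future diene.

Step 7
Reactants: 12 (3E,7R)-7-(tert-butyldimethylsilyloxy)-3,9-dimethyldeca-3,9-dien-2-one
Product: 14 (3E,7R)-7-(tert-butyldimethylsilyloxy)-3,9-dimethyl-2-(triethylsilyloxy)deca-1,3,9-triene, via lithium dienolate 13 (not isolated)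
Conditions: LiN(i-Pr)2, THF, −78 °C; Et3SiCl, Et3N, −78 → 0 °C
Reagents that add atoms: chlorotriethylsilane, CC[Si](Cl)(CC)CC
Why: Kinetic deprotonation of the methyl ketone at its α′-methyl group and O-silylation give the cross-conjugated 2-silyloxydiene with the E alkene unchanged; the triethylsilyl group withstands heating yet can later be removed beside the C8 tert-butyldimethylsilyl ether.

Step 8
Reactants: 14 (3E,7R)-7-(tert-butyldimethylsilyloxy)-3,9-dimethyl-2-(triethylsilyloxy)deca-1,3,9-triene
Product: 15 (4aR,6R,8aR)-6-(tert-butyldimethylsilyloxy)-1,4a-dimethyl-2-(triethylsilyloxy)-3,4,4a,5,6,7,8,8a-octahydronaphthalene (8α-silyloxy-3-silyloxy-11,12,13-trinor-5α-eudesm-3-ene)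
Conditions: PhMe (0.01 M), BHT (cat.), N,O-bis(trimethylsilyl)acetamide (5 mol%), base-washed sealed tube, 200 °C
Reagents that add atoms: none
Why: A concerted, thermally allowed suprafacial [4+2] cycloaddition of the 2-silyloxydiene C2=C3–C4=C5 with the unactivated alkene C10=C1 forms C1–C2 and C5–C10; the closest known reaction type is the thermal type 1 intramolecular Diels–Alder reaction of 1,7,9-decatrienes, including 2-silyloxydienes with unactivated dienophiles. Ring A is the six-membered ring made by the cycloaddition itself, and ring B is the six-membered ring closed through the four-carbon tether C6–C9 by the C5–C10 bond (fused mode). C10 is set relative to C8: in the chair-like tether the C8 silyloxy group sits equatorial, because an axial one would be syn-diaxial to the C10 methyl, and this decides which alkene face adds. C5 is set by the E geometry of the diene together with the tether-exo transition state, in which the C10 methyl and not the tether lies under the diene, and this gives the trans ring fusion. Regiochemistry is fixed by the tether, and the new alkene appears as the C3=C4 silyl enol ether. The step needs facial and trans-fusion selectivity; the first is secured by the substrate, but the second has only the bulk of the silyloxy-bearing tether under the diene in the endo mode as a bias, so a mixture with the cis-fused isomer should be expected. The isomers are separated at this stage, while C8 is still a stereocentre, so that the later oxidation of C8 cannot turn a diastereomer mixture into a loss of enantiomeric purity. Base-washed glass and the silylating scavenger protect both enol ethers at 200 °C.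

Step 9
Reactants: 15 (4aR,6R,8aR)-6-(tert-butyldimethylsilyloxy)-1,4a-dimethyl-2-(triethylsilyloxy)-3,4,4a,5,6,7,8,8a-octahydronaphthalene
Product: 18 8α-(tert-butyldimethylsilyloxy)-4α-hydroxy-11,12,13-trinor-5α-eudesman-3-one, via 3α,4α-epoxide 16 (not isolated), via 4α-triethylsilyloxy ketone 17 (not isolated)
Conditions: mCPBA, NaHCO3, CH2Cl2, −20 → 0 °C; then HF·pyridine, pyridine, THF, 0 °C
Reagents that add atoms: 3-chloroperoxybenzoic acid, OOC(=O)c1cccc(Cl)c1
Why: Rubottom oxidation: the peracid epoxidises the electron-rich tetrasubstituted enol ether from the α-face, opposite the axial C10 methyl, and ring opening with 1,4-silyl shift gives the α-silyloxy ketone; buffered fluoride then removes the triethylsilyl group selectively. This sets C4 with α-oxygen and β-methyl.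

Step 10
Reactants: 18 8α-(tert-butyldimethylsilyloxy)-4α-hydroxy-11,12,13-trinor-5α-eudesman-3-one
Product: 19 8α-(tert-butyldimethylsilyloxy)-11,12,13-trinor-5α-eudesmane-3α,4α-diol
Conditions: LiBH(s-Bu)3 (2.5 equiv), THF, −78 °C; aq. NH4Cl
Reagents that add atoms: none
Why: The bulky trialkylborohydride attacks the C3 ketone along the equatorial trajectory, because axial approach on the α-face is blocked by the axial hydrogens at C1 and C5, as in 4,4-dimethyl-3-oxo triterpenoids; this gives the axial 3α-alcohol, cis to the C4 oxygen.

Step 11
Reactants: 19 8α-(tert-butyldimethylsilyloxy)-11,12,13-trinor-5α-eudesmane-3α,4α-diol; 20 angelic acid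
Product: 22 3α-angeloyloxy-8α-(tert-butyldimethylsilyloxy)-11,12,13-trinor-5α-eudesman-4α-ol, via angelic 2,4,6-trichlorobenzoic anhydride 21 (not isolated)
Conditions: 20, 2,4,6-Cl3C6H2COCl, Et3N, PhMe, rt; then 19, 80 °C
Reagents that add atoms: angelic acid (20), C/C=C(/C)C(=O)O
Why: Yamaguchi-type esterification through the mixed anhydride without a nucleophilic catalyst, the conditions that transfer the angeloyl group with little Z to E isomerisation; only the secondary hydroxyl reacts, the tertiary one being far less nucleophilic.

Step 12
Reactants: 22 3α-angeloyloxy-8α-(tert-butyldimethylsilyloxy)-11,12,13-trinor-5α-eudesman-4α-ol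
Product: 23 4α-acetoxy-3α-angeloyloxy-8α-(tert-butyldimethylsilyloxy)-11,12,13-trinor-5α-eudesmane
Conditions: Ac2O, DMAP, Et3N, CH2Cl2, rt → 40 °C
Reagents that add atoms: acetic anhydride, CC(=O)OC(C)=O
Why: DMAP-catalysed acetylation (Steglich conditions) acylates tertiary alcohols; the silyl ether and the angelate tolerate the mild temperature, and acyl migration is no longer possible once both oxygens are acylated.

Step 13
Reactants: 23 4α-acetoxy-3α-angeloyloxy-8α-(tert-butyldimethylsilyloxy)-11,12,13-trinor-5α-eudesmane
Product: 24 4α-acetoxy-3α-angeloyloxy-11,12,13-trinor-5α-eudesman-8α-ol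
Conditions: HF·pyridine, pyridine, THF, 0 °C → rt
Reagents that add atoms: none
Why: Fluoride-mediated cleavage of the secondary silyl ether under buffered, non-basic conditions that leave both esters untouched.

Step 14
Reactants: 24 4α-acetoxy-3α-angeloyloxy-11,12,13-trinor-5α-eudesman-8α-ol
Product: 25 4α-acetoxy-3α-angeloyloxy-11,12,13-trinor-5α-eudesman-8-one
Conditions: Dess–Martin periodinane, NaHCO3, CH2Cl2, rt
Reagents that add atoms: none
Why: Dess–Martin oxidation of a secondary alcohol under buffered neutral conditions; the C8 stereocentre, whose task ended in step 8, is erased.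

Step 15
Reactants: 25 4α-acetoxy-3α-angeloyloxy-11,12,13-trinor-5α-eudesman-8-one
Product: 26 4α-acetoxy-3α-angeloyloxy-8-(trimethylsilyloxy)-11,12,13-trinor-5α-eudesm-7-ene
Conditions: Me3SiOTf, Et3N, CH2Cl2, 0 °C
Reagents that add atoms: trimethylsilyl trifluoromethanesulfonate, C[Si](C)(C)OS(=O)(=O)C(F)(F)F
Why: Soft enolisation of the ketone by silyl triflate and amine does not touch the esters; it goes towards C7, since C9 is neopentyl and a C8=C9 double bond next to the quaternary C10 is the less stable isomer (the behaviour of 2-oxo-5α-steroids).

Step 16
Reactants: 26 4α-acetoxy-3α-angeloyloxy-8-(trimethylsilyloxy)-11,12,13-trinor-5α-eudesm-7-ene; 27 acetone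
Product: 28 4α-acetoxy-3α-angeloyloxy-11-hydroxy-5α-eudesman-8-one (C7 epimers)
Conditions: TiCl4, acetone, CH2Cl2, −78 °C; aq. NaHCO3
Reagents that add atoms: acetone (27), CC(C)=O
Why: Mukaiyama aldol addition: acetone activated by TiCl4 is attacked by the enol silane at C7 under non-basic conditions, so neither ester is enolised; the configuration at C7 is irrelevant because this carbon becomes sp2 in step 17.

Step 17
Reactants: 28 4α-acetoxy-3α-angeloyloxy-11-hydroxy-5α-eudesman-8-one
Product: 30 4α-acetoxy-3α-angeloyloxy-5α-eudesm-7(11)-en-8-one, via C11 methanesulfonate 29 (not isolated)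
Conditions: MsCl, Et3N, CH2Cl2, 0 °C → rt; then DBU, rt
Reagents that add atoms: none
Why: Mesylation of the tertiary alcohol through sulfene and E1cB elimination through the C8 enolate give the conjugated, tetrasubstituted isopropylidene enone; the amidine base moves any isopropenyl isomer into conjugation.

Step 18
Reactants: 30 4α-acetoxy-3α-angeloyloxy-5α-eudesm-7(11)-en-8-one
Product: 31 4α-acetoxy-3α-angeloyloxy-11-hydroperoxy-5α-eudesm-6-en-8-one (target)
Conditions: O2, hν (visible), tetraphenylporphyrin (cat.), CH2Cl2, 0 °C
Reagents that add atoms: oxygen, O=O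
Why: Schenck ene reaction of singlet oxygen with an s-cis α,β-unsaturated ketone: oxygen bonds to the β-carbon C11 and the allylic hydrogen is taken from the substituent geminal to the carbonyl (C6), which moves the double bond to C6=C7 in conjugation with C8=O. The s-cis tetrasubstituted enone should react much faster than the trisubstituted angelate, and no stereocentre is created.

## Compound list

1 | (S)-epichlorohydrin | ClC[C@@H]1CO1 | starting material
2 | isopropenylmagnesium bromide | CC(=C)[Mg]Br | starting material
3 | (S)-1-chloro-4-methylpent-4-en-2-ol | ClC[C@@H](O)CC(C)=C | intermediate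
4 | (S)-2-(2-methylprop-2-en-1-yl)oxirane | C=C(C)C[C@H]1CO1 | intermediate
5 | acetonitrile | CC#N | starting material
6 | lithioacetonitrile | [Li]CC#N | intermediate
7 | (R)-4-hydroxy-6-methylhept-6-enenitrile | N#CCC[C@@H](O)CC(C)=C | intermediate
8 | (R)-4-(tert-butyldimethylsilyloxy)-6-methylhept-6-enenitrile | N#CCC[C@@H](O[Si](C)(C)C(C)(C)C)CC(C)=C | intermediate
9 | N-(diisobutylalumanyl)imine of aldehyde 10 | CC(C)C[Al](CC(C)C)N=CCC[C@@H](O[Si](C)(C)C(C)(C)C)CC(C)=C | intermediate
10 | (R)-4-(tert-butyldimethylsilyloxy)-6-methylhept-6-enal | O=CCC[C@@H](O[Si](C)(C)C(C)(C)C)CC(C)=C | intermediate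
11 | 3-(triphenyl-λ5-phosphanylidene)butan-2-one | CC(=O)C(C)=P(c1ccccc1)(c1ccccc1)c1ccccc1 | starting material
12 | (3E,7R)-7-(tert-butyldimethylsilyloxy)-3,9-dimethyldeca-3,9-dien-2-one | CC(=O)/C(C)=C/CC[C@@H](O[Si](C)(C)C(C)(C)C)CC(C)=C | intermediate
13 | lithium dienolate of 12 | [Li]OC(=C)/C(C)=C/CC[C@@H](O[Si](C)(C)C(C)(C)C)CC(C)=C | intermediate
14 | (3E,7R)-7-(tert-butyldimethylsilyloxy)-3,9-dimethyl-2-(triethylsilyloxy)deca-1,3,9-triene | C=C(O[Si](CC)(CC)CC)/C(C)=C/CC[C@@H](O[Si](C)(C)C(C)(C)C)CC(C)=C | intermediate
15 | (4aR,6R,8aR)-6-(tert-butyldimethylsilyloxy)-1,4a-dimethyl-2-(triethylsilyloxy)-3,4,4a,5,6,7,8,8a-octahydronaphthalene | CC1=C(O[Si](CC)(CC)CC)CC[C@]2(C)C[C@H](O[Si](C)(C)C(C)(C)C)CC[C@@H]12 | intermediate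
16 | 3α,4α-epoxy-8α-(tert-butyldimethylsilyloxy)-3β-(triethylsilyloxy)-11,12,13-trinor-5α-eudesmane | CC[Si](CC)(CC)O[C@@]12CC[C@]3(C)C[C@H](O[Si](C)(C)C(C)(C)C)CC[C@H]3[C@]1(C)O2 | intermediate
17 | 8α-(tert-butyldimethylsilyloxy)-4α-(triethylsilyloxy)-11,12,13-trinor-5α-eudesman-3-one | O=C1CC[C@]2(C)C[C@H](O[Si](C)(C)C(C)(C)C)CC[C@H]2[C@]1(C)O[Si](CC)(CC)CC | intermediate
18 | 8α-(tert-butyldimethylsilyloxy)-4α-hydroxy-11,12,13-trinor-5α-eudesman-3-one | O=C1CC[C@]2(C)C[C@H](O[Si](C)(C)C(C)(C)C)CC[C@H]2[C@]1(C)O | intermediate
19 | 8α-(tert-butyldimethylsilyloxy)-11,12,13-trinor-5α-eudesmane-3α,4α-diol | O[C@@H]1CC[C@]2(C)C[C@H](O[Si](C)(C)C(C)(C)C)CC[C@H]2[C@]1(C)O | intermediate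
20 | angelic acid, (Z)-2-methylbut-2-enoic acid | C/C=C(/C)C(=O)O | starting material
21 | angelic 2,4,6-trichlorobenzoic anhydride | C/C=C(/C)C(=O)OC(=O)c1c(Cl)cc(Cl)cc1Cl | intermediate
22 | 3α-angeloyloxy-8α-(tert-butyldimethylsilyloxy)-11,12,13-trinor-5α-eudesman-4α-ol | C/C=C(/C)C(=O)O[C@@H]1CC[C@]2(C)C[C@H](O[Si](C)(C)C(C)(C)C)CC[C@H]2[C@]1(C)O | intermediate
23 | 4α-acetoxy-3α-angeloyloxy-8α-(tert-butyldimethylsilyloxy)-11,12,13-trinor-5α-eudesmane | C/C=C(/C)C(=O)O[C@@H]1CC[C@]2(C)C[C@H](O[Si](C)(C)C(C)(C)C)CC[C@H]2[C@]1(C)OC(C)=O | intermediate
24 | 4α-acetoxy-3α-angeloyloxy-11,12,13-trinor-5α-eudesman-8α-ol | C/C=C(/C)C(=O)O[C@@H]1CC[C@]2(C)C[C@H](O)CC[C@H]2[C@]1(C)OC(C)=O | intermediate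
25 | 4α-acetoxy-3α-angeloyloxy-11,12,13-trinor-5α-eudesman-8-one | C/C=C(/C)C(=O)O[C@@H]1CC[C@]2(C)CC(=O)CC[C@H]2[C@]1(C)OC(C)=O | intermediate
26 | 4α-acetoxy-3α-angeloyloxy-8-(trimethylsilyloxy)-11,12,13-trinor-5α-eudesm-7-ene | C/C=C(/C)C(=O)O[C@@H]1CC[C@]2(C)CC(O[Si](C)(C)C)=CC[C@H]2[C@]1(C)OC(C)=O | intermediate
27 | acetone | CC(C)=O | starting material
28 | 4α-acetoxy-3α-angeloyloxy-11-hydroxy-5α-eudesman-8-one (C7 epimers) | C/C=C(/C)C(=O)O[C@@H]1CC[C@]2(C)CC(=O)C(C(C)(C)O)C[C@H]2[C@]1(C)OC(C)=O | intermediate
29 | 4α-acetoxy-3α-angeloyloxy-11-(methanesulfonyloxy)-5α-eudesman-8-one | C/C=C(/C)C(=O)O[C@@H]1CC[C@]2(C)CC(=O)C(C(C)(C)OS(C)(=O)=O)C[C@H]2[C@]1(C)OC(C)=O | intermediate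
30 | 4α-acetoxy-3α-angeloyloxy-5α-eudesm-7(11)-en-8-one | C/C=C(/C)C(=O)O[C@@H]1CC[C@]2(C)CC(=O)C(=C(C)C)C[C@H]2[C@]1(C)OC(C)=O | intermediate
31 | 4α-acetoxy-3α-angeloyloxy-11-hydroperoxy-5α-eudesm-6-en-8-one, (3R,4S,5R,10R) | C/C=C(/C)C(=O)O[C@@H]1CC[C@]2(C)CC(=O)C(C(C)(C)OO)=C[C@H]2[C@]1(C)OC(C)=O | target

## Step count and least certain steps

Total step count: 18. Longest linear sequence: 18 steps, from 1 to 31; compounds 2, 5, 11, 20 and 27 enter as purchased reagents.

**Step 8 (key step).**
- What may go wrong: discrimination between the tether-exo and tether-endo transition states may be insufficient, so that the trans ring fusion is not favoured. The cycloaddition of an unactivated 1,1-disubstituted alkene may also be slow enough for thermal desilylation to compete.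
- Fallback: the ring fusion is taken out of the cycloaddition. It sets out from 15 as obtained, mixed with its cis-fused C5 epimer F1, and returns to the route at 15 as a single isomer. Saegusa–Ito oxidation of the mixture (Pd(OAc)2, MeCN, through a divalent palladium enolate) removes the C5 stereocentre and gives the enone F2 from both isomers. Reduction with Li/NH3 (THF, t-BuOH, −78 °C) protonates C5 to the trans-fused lithium enolate F3, the known outcome for 4-methyl-octal-4-en-3-ones with an angular methyl group. Trapping with Et3SiCl/Et3N regenerates 15.
- Limit of the fallback: adducts with the opposite configuration at C10 remain diastereomers of F2 while C8 is a carbinol and are removed by chromatography. Should they dominate, the enantiomer of 1 would be used.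

**Step 10.**
- What may go wrong: hydride may be delivered in part along the axial trajectory (chelation of lithium between the C3 carbonyl and the C4 oxygen favours it), which would erode the 3α selectivity. Base-induced α-ketol rearrangement is a second possibility.
- Fallback: both oxygens are introduced from the α-face in one dihydroxylation. It sets out from 15 and returns at 19. MeLi cleaves the silyl enol ether to the lithium enolate F3 (the species of the previous fallback). PhNTf2 gives the enol triflate F4. Reduction with Pd(OAc)2/PPh3, HCO2H and n-Bu3N gives the alkene F5. OsO4 (cat.) with N-methylmorpholine N-oxide then adds anti to the C10 methyl and gives 19.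

**Step 11.**
- What may go wrong: the angeloyl group may isomerise from Z to E during activation, and acylation of the hindered axial alcohol may be slow.
- Fallback: the Z alkene is built after the ester bond. It sets out from 19 and returns at 22. The diol is esterified at O3 with 2-[bis(2,2,2-trifluoroethoxy)phosphoryl]propanoic acid (DCC, DMAP) to the phosphonate ester F6. Still–Gennari olefination with acetaldehyde (KN(SiMe3)2, 18-crown-6, THF, −78 °C, one extra equivalent of base for the tertiary hydroxyl) gives the Z-configured ester 22.

**Step 16.**
- What may go wrong: the Lewis acid may ionise the tertiary acetate, or the aldol may revert or give low conversion with the enolisable ketone electrophile.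
- Fallback: the enolate is generated reductively under neutral conditions. It sets out from 26 and returns at 28. N-Bromosuccinimide (THF, 0 °C) converts the enol silane into the bromo ketone F7. SmI2 with acetone (THF, −78 °C, Reformatsky-type addition of the samarium enolate) gives 28.

## Further compounds

F1 | step 8 | (4aR,6R,8aS)-6-(tert-butyldimethylsilyloxy)-1,4a-dimethyl-2-(triethylsilyloxy)-3,4,4a,5,6,7,8,8a-octahydronaphthalene (cis-fused C5 epimer of 15) | CC1=C(O[Si](CC)(CC)CC)CC[C@]2(C)C[C@H](O[Si](C)(C)C(C)(C)C)CC[C@H]12
F2 | step 8 | 8α-(tert-butyldimethylsilyloxy)-11,12,13-trinoreudesm-4-en-3-one | O=C1CC[C@]2(C)C[C@H](O[Si](C)(C)C(C)(C)C)CCC2=C1C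
F3 | step 8 | lithium 8α-(tert-butyldimethylsilyloxy)-11,12,13-trinor-5α-eudesm-3-en-3-olate | CC1=C(O[Li])CC[C@]2(C)C[C@H](O[Si](C)(C)C(C)(C)C)CC[C@@H]12
F4 | step 10 | 8α-(tert-butyldimethylsilyloxy)-11,12,13-trinor-5α-eudesm-3-en-3-yl trifluoromethanesulfonate | CC1=C(OS(=O)(=O)C(F)(F)F)CC[C@]2(C)C[C@H](O[Si](C)(C)C(C)(C)C)CC[C@@H]12
F5 | step 10 | 8α-(tert-butyldimethylsilyloxy)-11,12,13-trinor-5α-eudesm-3-ene | CC1=CCC[C@]2(C)C[C@H](O[Si](C)(C)C(C)(C)C)CC[C@@H]12
F6 | step 11 | 8α-(tert-butyldimethylsilyloxy)-4α-hydroxy-11,12,13-trinor-5α-eudesman-3α-yl 2-[bis(2,2,2-trifluoroethoxy)phosphoryl]propanoate | CC(C(=O)O[C@@H]1CC[C@]2(C)C[C@H](O[Si](C)(C)C(C)(C)C)CC[C@H]2[C@]1(C)O)P(=O)(OCC(F)(F)F)OCC(F)(F)F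
F7 | step 16 | 4α-acetoxy-3α-angeloyloxy-7-bromo-11,12,13-trinor-5α-eudesman-8-one | C/C=C(/C)C(=O)O[C@@H]1CC[C@]2(C)CC(=O)C(Br)C[C@H]2[C@]1(C)OC(C)=O
A1 | alternative 1 | 4-methyl-4-[(2-methyl-1,3-dioxolan-2-yl)methyl]cyclohexa-2,5-dien-1-one | O=C1C=CC(C)(CC2(C)OCCO2)C=C1
A2 | alternative 1 | 5-ethenyl-4,6-dimethyl-4-[(2-methyl-1,3-dioxolan-2-yl)methyl]cyclohex-2-en-1-one | O=C1C=C[C@](C)(CC2(C)OCCO2)[C@@H](C=C)[C@@H]1C
A3 | alternative 2 | 4-(3-hydroxy-2,6-dimethylphenyl)-2-methylidenebutyl methyl carbonate | Cc1ccc(O)c(C)c1CCC(=C)COC(=O)OC
A4 | alternative 2 | 1,4a-dimethyl-6-methylidene-5,6,7,8-tetrahydro-4aH-naphthalen-2-one | O=C1C=C[C@]2(C)CC(=C)CCC2=C1C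
A5 | alternative 3 | 2-(tert-butyldimethylsilyloxy)buta-1,3-diene | C=CC(=C)O[Si](C)(C)C(C)(C)C
A6 | alternative 3 | methyl (E)-2-methyl-4-oxopent-2-enoate | COC(=O)/C(C)=C/C(C)=O
A7 | alternative 3 | methyl 6-acetyl-3-(tert-butyldimethylsilyloxy)-1-methylcyclohex-3-ene-1-carboxylate | COC(=O)[C@]1(C)CC(O[Si](C)(C)C(C)(C)C)=CC[C@H]1C(C)=O
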